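**Retrosynthetic overview**

1. Torilin (guaiane numbering: cyclopentenone C1–C5 with C3=O and C4–CH3; seven-membered ring C1, C5–C10; C11 = carbinol carbon on C7) ⇐ diol enone 21 by C8 angeloylation, then C11 acetylation; 21 ⇐ tricyclic dienone 17 by 1,6-reduction (sets C10), base equilibration (sets C1) and acetonide cleavage.
2. 17 ⇐ acyclic allenyne 15 by a rhodium-catalysed allenic Pauson–Khand reaction with CO: the bonds C1–C5, C2–C3 and C3–C4 form in one operation.
3. Enabling feature: the cyclopentenone C1–C2–C3(=O)–C4(CH3)=C5 is a [2+2+1] retron (C4=C5 from a but-2-ynyl alkyne, C3 from CO, C1–C2 from an allene π-bond), and C10, the methyl-bearing ring carbon next to C1, can be the third allene carbon (C10=C1=C2); the 1,3-diol O8–C8–C7–C11–O allows a temporary dioxane ring, absent from the target, that folds the chain.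
4. 15 ⇐ Evans syn-aldol of N-hex-4-ynoyl oxazolidinone 4 with 3-methylbut-3-enal 6 (sets C7 and C8), MeMgBr (builds C11), acetonide, then methallyl → allene (dibromocarbene, MeLi).
5. Ring order: temporary dioxane (step 6); seven-membered ring and then cyclopentenone within step 9, the cyclopentenone being the last ring closed; dioxane removed in step 11.

Key step: step 9

**Remarks on the chemistry**

- Compounds 1, 2, 5 and 22 are taken as commercially available.
- In the target, the C8 oxygen, the C7 side chain, the C10 methyl and H1 lie on one face of the seven-membered ring; H7, H8 and H10 lie on the other.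
- Assumption: at the epimerizable carbon C1, the natural arrangement (C2 trans to the C10 methyl) is taken to be the thermodynamically preferred one.

**Route**

Step 1
Reactants: 1 hex-4-ynoic acid; 2 (S)-4-benzyl-1,3-oxazolidin-2-one
Product: 4 (S)-4-benzyl-3-(hex-4-ynoyl)-1,3-oxazolidin-2-one, via mixed pivalic anhydride 3 (not isolated)
Conditions: PivCl, Et3N, THF, −20 °C; then 2, LiCl, −20 °C to rt
Reagents that add atoms: none
Why: One-pot mixed-anhydride N-acylation of an Evans auxiliary, in which the hindered pivaloyl carbonyl of 3 directs the LiCl-activated oxazolidinone to the hex-4-ynoyl carbonyl and no stereocentre is touched.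

Step 2
Reactants: 5 3-methylbut-3-en-1-ol
Product: 6 3-methylbut-3-enal
Conditions: Dess–Martin periodinane, NaHCO3, CH2Cl2, 0 °C; filtered cold and used at once as a CH2Cl2 solution
Reagents that add atoms: none
Why: Buffered Dess–Martin oxidation is neutral and fast, so the β,γ-unsaturated aldehyde should form without migration of the double bond into conjugation if it is used immediately.

Step 3
Reactants: 4 (S)-4-benzyl-3-(hex-4-ynoyl)-1,3-oxazolidin-2-one; 6 3-methylbut-3-enal
Product: 9 (S)-4-benzyl-3-[(2S,3R)-2-(but-2-yn-1-yl)-3-hydroxy-5-methylhex-5-enoyl]-1,3-oxazolidin-2-one, via Z-boron enolate 7 (not isolated), via boron aldolate 8 (not isolated)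
Conditions: Bu2BOTf, i-Pr2NEt, CH2Cl2, −78 to 0 °C; then 6, −78 to 0 °C; pH 7 buffer, MeOH, 30% H2O2, 0 °C
Reagents that add atoms: none
Why: Evans syn-aldol reaction in which the Z-boron enolate 7 reacts through a closed Zimmerman–Traxler chair with the benzyl group of the auxiliary shielding one enolate face, which sets C7 (S) and C8 (R) together as the syn pair that becomes the cis C7/C8 relationship of the target.

Step 4
Reactants: 9 (S)-4-benzyl-3-[(2S,3R)-2-(but-2-yn-1-yl)-3-hydroxy-5-methylhex-5-enoyl]-1,3-oxazolidin-2-one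
Product: 10 methyl (2S,3R)-2-(but-2-yn-1-yl)-3-hydroxy-5-methylhex-5-enoate
Conditions: Sm(OTf)3 (10 mol %), MeOH, rt
Reagents that add atoms: methanol, CO
Why: Lewis-acid-catalysed methanolysis (transesterification) of the chelating β-hydroxy imide releases the auxiliary under non-basic conditions, so neither retro-aldol cleavage nor epimerization at C7 is expected.

Step 5
Reactants: 10 methyl (2S,3R)-2-(but-2-yn-1-yl)-3-hydroxy-5-methylhex-5-enoate
Product: 11 (3S,4R)-3-(but-2-yn-1-yl)-2,6-dimethylhept-6-ene-2,4-diol
Conditions: MeMgBr (5 equiv), THF, 0 °C to rt; aq NH4Cl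
Reagents that add atoms: methylmagnesium bromide, C[Mg]Br
Why: Double Grignard addition to the ester, after deprotonation of the hydroxyl, builds the C11 tertiary carbinol without forming a stereocentre and faster than enolization at C7.

Step 6
Reactants: 11 (3S,4R)-3-(but-2-yn-1-yl)-2,6-dimethylhept-6-ene-2,4-diol
Product: 12 (5S,6R)-5-(but-2-yn-1-yl)-2,2,4,4-tetramethyl-6-(2-methylprop-2-en-1-yl)-1,3-dioxane
Conditions: 2,2-dimethoxypropane, PPTS (cat.), CH2Cl2, rt
Reagents that add atoms: 2,2-dimethoxypropane, COC(C)(C)OC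
Why: Acid-catalysed transketalization ties O8 and O11 into a 1,3-dioxane, a temporary ring that protects both hydroxyls in one step and holds the C6 and C9 chains cis on a six-membered ring for the later ring closure.

Step 7
Reactants: 12 (5S,6R)-5-(but-2-yn-1-yl)-2,2,4,4-tetramethyl-6-(2-methylprop-2-en-1-yl)-1,3-dioxane
Product: 13 (5S,6R)-5-(but-2-yn-1-yl)-6-[(2,2-dibromo-1-methylcyclopropyl)methyl]-2,2,4,4-tetramethyl-1,3-dioxane (both epimers at the cyclopropane carbon)
Conditions: CHBr3, KOt-Bu, pentane, −10 °C to rt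
Reagents that add atoms: bromoform, BrC(Br)Br
Why: Dibromocarbene cyclopropanation (Doering–Hoffmann) should occur at the electron-rich 1,1-disubstituted alkene much faster than at the internal alkyne, and the uncontrolled cyclopropane stereocentre is erased in step 8.

Step 8
Reactants: 13 (5S,6R)-5-(but-2-yn-1-yl)-6-[(2,2-dibromo-1-methylcyclopropyl)methyl]-2,2,4,4-tetramethyl-1,3-dioxane
Product: 15 (5S,6R)-5-(but-2-yn-1-yl)-2,2,4,4-tetramethyl-6-(2-methylbuta-2,3-dien-1-yl)-1,3-dioxane, via lithium bromocarbenoid 14 (not isolated)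
Conditions: MeLi, Et2O, −78 to −30 °C
Reagents that add atoms: none
Why: Doering–Moore–Skattebøl reaction in which bromine–lithium exchange gives carbenoid 14, whose α-elimination and cyclopropylidene ring opening should deliver the 1,1-disubstituted allene with the former bromoform carbon as the central allene carbon C1.

Step 9
Reactants: 15 (5S,6R)-5-(but-2-yn-1-yl)-2,2,4,4-tetramethyl-6-(2-methylbuta-2,3-dien-1-yl)-1,3-dioxane
Product: 17 (7S,8R)-8,11-(isopropylidenedioxy)guaia-1(10),4-dien-3-one, via rhodacyclopentene 16 (not isolated)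
Conditions: [Rh(CO)2Cl]2 (5 mol %), CO (1 atm), toluene (0.02 M), 90 °C
Reagents that add atoms: carbon monoxide, [C-]#[O+]
Why: Allenic Pauson–Khand reaction ([2+2+1] cyclocarbonylation) in which monovalent rhodium binds the alkyne and the terminal C1=C2 π-bond of the allene, oxidative cyclization forms the C1–C5 bond to give the trivalent rhodacyclopentene 16, CO inserts into a Rh–C bond and reductive elimination completes the C2–C3 and C3–C4 bonds. The closest known reaction type is the [Rh(CO)2Cl]2-catalysed cyclocarbonylation of allenynes with a four-atom tether, which gives 4-alkylidenecyclopentenones of the bicyclo[5.3.0]decadienone type. The seven-membered ring closes first, by C–C bond formation between the inner alkyne carbon C5 and the central allene carbon C1 so that the C10=C1 bond stays inside the ring and C2 outside it, and the cyclopentenone closes last, by carbonyl insertion and reductive elimination at rhodium. No stereocentre is created (C1, C5 and C10 are sp2) and C7 and C8 are carried through unchanged, C1 and C10 being set in step 10. The step needs selectivity for the distal over the proximal allene π-bond, which rhodium provides and the methyl group on C10 reinforces, and for cyclocarbonylation over cycloisomerization, which is secured because the distal allene carbon is an unsubstituted CH2 that offers no β-hydrogen for an ene-type pathway. The cis-disubstituted dioxane holds the two chains gauche, which should raise the population of the folded conformer needed for the seven-membered ring and disfavour oligomerization at the dilution used.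

Step 10
Reactants: 17 (7S,8R)-8,11-(isopropylidenedioxy)guaia-1(10),4-dien-3-one
Product: 20 (1R,7S,8R,10S)-8,11-(isopropylidenedioxy)guai-4-en-3-one, via lithium dienolate 18 (not isolated), via deconjugated enone 19 (not isolated)
Conditions: Li (2.2 equiv), NH3(l)/THF, −78 °C; solid NH4Cl; then NaOMe (cat.), MeOH, rt
Reagents that add atoms: none
Why: Dissolving-metal 1,6-reduction of a linear dienone (as with steroidal 4,6-dien-3-ones) should add two electrons and protonate the δ-carbon C10 on the face opposite the pseudo-axial C8–O bond of the cis-fused dioxane, which places the C10 methyl cis to O8, after which methoxide moves the double bond of 19 into conjugation and equilibrates the epimerizable γ-carbon C1 to the arrangement with C2 trans to the C10 methyl.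

Step 11
Reactants: 20 (1R,7S,8R,10S)-8,11-(isopropylidenedioxy)guai-4-en-3-one
Product: 21 (1R,7S,8R,10S)-8,11-dihydroxyguai-4-en-3-one
Conditions: AcOH/THF/H2O (3:1:1), 40 °C
Reagents that add atoms: none
Why: Mild acetal hydrolysis should cleave the strained tetramethyl-1,3-dioxane without dehydrating the tertiary alcohol, and C1 already sits at its thermodynamic configuration.

Step 12
Reactants: 21 (1R,7S,8R,10S)-8,11-dihydroxyguai-4-en-3-one; 22 angelic acid
Product: 24 (1R,7S,8R,10S)-8-angeloyloxy-11-hydroxyguai-4-en-3-one, via mixed angelic anhydride 23 (not isolated)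
Conditions: 22, 2,4,6-trichlorobenzoyl chloride, Et3N, toluene, rt; then 21, 80 °C
Reagents that add atoms: none
Why: Yamaguchi-type esterification through mixed anhydride 23 without DMAP should acylate only the secondary C8 hydroxyl, the tertiary C11 hydroxyl being inert, and is the established way to make angelates without Z-to-E isomerization to the tiglate.

Step 13
Reactants: 24 (1R,7S,8R,10S)-8-angeloyloxy-11-hydroxyguai-4-en-3-one
Product: 25 torilin, (1R,7S,8R,10S)-11-acetoxy-8-angeloyloxyguai-4-en-3-one
Conditions: Ac2O, Sc(OTf)3 (2 mol %), MeCN, −20 °C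
Reagents that add atoms: acetic anhydride, CC(=O)OC(C)=O
Why: Sc(OTf)3-catalysed acylation with acetic anhydride esterifies hindered tertiary alcohols at low temperature, conditions under which the angelate geometry, the enone and C1 should be stable.

**Compound list**

1 | hex-4-ynoic acid | CC#CCCC(=O)O | starting material
2 | (S)-4-benzyl-1,3-oxazolidin-2-one | O=C1N[C@@H](Cc2ccccc2)CO1 | starting material
3 | hex-4-ynoic pivalic anhydride (mixed pivalic anhydride, not isolated) | CC#CCCC(=O)OC(=O)C(C)(C)C | intermediate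
4 | (S)-4-benzyl-3-(hex-4-ynoyl)-1,3-oxazolidin-2-one | CC#CCCC(=O)N1[C@@H](Cc2ccccc2)COC1=O | intermediate
5 | 3-methylbut-3-en-1-ol | C=C(C)CCO | starting material
6 | 3-methylbut-3-enal | C=C(C)CC=O | intermediate
7 | Z-dibutylboron enolate of 4 (not isolated) | CC#CC/C=C(\OB(CCCC)CCCC)N1[C@@H](Cc2ccccc2)COC1=O | intermediate
8 | dibutylboron aldolate of 9 (not isolated) | C=C(C)C[C@@H](OB(CCCC)CCCC)[C@H](CC#CC)C(=O)N1[C@@H](Cc2ccccc2)COC1=O | intermediate
9 | (S)-4-benzyl-3-[(2S,3R)-2-(but-2-yn-1-yl)-3-hydroxy-5-methylhex-5-enoyl]-1,3-oxazolidin-2-one | C=C(C)C[C@@H](O)[C@H](CC#CC)C(=O)N1[C@@H](Cc2ccccc2)COC1=O | intermediate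
10 | methyl (2S,3R)-2-(but-2-yn-1-yl)-3-hydroxy-5-methylhex-5-enoate | C=C(C)C[C@@H](O)[C@H](CC#CC)C(=O)OC | intermediate
11 | (3S,4R)-3-(but-2-yn-1-yl)-2,6-dimethylhept-6-ene-2,4-diol | C=C(C)C[C@@H](O)[C@H](CC#CC)C(C)(C)O | intermediate
12 | (5S,6R)-5-(but-2-yn-1-yl)-2,2,4,4-tetramethyl-6-(2-methylprop-2-en-1-yl)-1,3-dioxane | CC1(C)O[C@H](CC(C)=C)[C@H](CC#CC)C(C)(C)O1 | intermediate
13 | (5S,6R)-5-(but-2-yn-1-yl)-6-[(2,2-dibromo-1-methylcyclopropyl)methyl]-2,2,4,4-tetramethyl-1,3-dioxane (both epimers at the cyclopropane carbon) | CC1(C)O[C@H](CC2(C)CC2(Br)Br)[C@H](CC#CC)C(C)(C)O1 | intermediate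
14 | 1-bromo-1-lithiocyclopropane carbenoid derived from 13 (not isolated) | CC1(C)O[C@H](CC2(C)CC2([Li])Br)[C@H](CC#CC)C(C)(C)O1 | intermediate
15 | (5S,6R)-5-(but-2-yn-1-yl)-2,2,4,4-tetramethyl-6-(2-methylbuta-2,3-dien-1-yl)-1,3-dioxane | CC1(C)O[C@H](CC(C)=C=C)[C@H](CC#CC)C(C)(C)O1 | intermediate
16 | rhodacyclopentene with rhodium bound to C2 and C4 (CO and chloride ligands on rhodium not drawn, not isolated) | CC1(C)O[C@@H]2CC(C)=C3C[Rh]C(C)=C3C[C@@H]2C(C)(C)O1 | intermediate
17 | (7S,8R)-8,11-(isopropylidenedioxy)guaia-1(10),4-dien-3-one | CC1(C)O[C@@H]2CC(C)=C3CC(=O)C(C)=C3C[C@@H]2C(C)(C)O1 | intermediate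
18 | lithium dienolate O–C3=C4–C5=C1 with C10 (S)-configured (not isolated) | CC1(C)O[C@@H]2C[C@H](C)C3=C(C(C)=C([O-])C3)C[C@@H]2C(C)(C)O1.[Li+] | intermediate
19 | (7S,8R,10S)-8,11-(isopropylidenedioxy)guai-1(5)-en-3-one, both epimers at C4 (not isolated) | CC1(C)O[C@@H]2C[C@H](C)C3=C(C(C)C(=O)C3)C[C@@H]2C(C)(C)O1 | intermediate
20 | (1R,7S,8R,10S)-8,11-(isopropylidenedioxy)guai-4-en-3-one | CC1(C)O[C@@H]2C[C@H](C)[C@H]3CC(=O)C(C)=C3C[C@@H]2C(C)(C)O1 | intermediate
21 | (1R,7S,8R,10S)-8,11-dihydroxyguai-4-en-3-one | O[C@@H]1C[C@H](C)[C@H]2CC(=O)C(C)=C2C[C@@H]1C(C)(C)O | intermediate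
22 | angelic acid, (Z)-2-methylbut-2-enoic acid | C/C=C(/C)C(=O)O | starting material
23 | angelic 2,4,6-trichlorobenzoic anhydride (not isolated) | C/C=C(/C)C(=O)OC(=O)c1c(Cl)cc(Cl)cc1Cl | intermediate
24 | (1R,7S,8R,10S)-8-angeloyloxy-11-hydroxyguai-4-en-3-one | C/C=C(/C)C(=O)O[C@@H]1C[C@H](C)[C@H]2CC(=O)C(C)=C2C[C@@H]1C(C)(C)O | intermediate
25 | torilin, (1R,7S,8R,10S)-11-acetoxy-8-angeloyloxyguai-4-en-3-one | C/C=C(/C)C(=O)O[C@@H]1C[C@H](C)[C@H]2CC(=O)C(C)=C2C[C@@H]1C(C)(C)OC(C)=O | target

**Step count**

Total: 13 steps. Longest linear sequence: 12 steps (steps 1 and 3–13, from hex-4-ynoic acid); step 2 is a one-step side branch.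

**Steps most likely to fail**

1. Step 10. What may go wrong: protonation of the C10 carbanion on the dioxane-bearing face (poor facial selectivity), or protonation at C5 instead of C10, so that the C10 methyl ends up trans to O8 or the wrong enone results. Fallback: set out from 17 and replace electron transfer by surface hydrogenation (H2, 1 atm, palladium on carbon, EtOAc). Both hydrogens would then be delivered syn from the catalyst to the less hindered face of the C1=C10 bond, giving (1S,7S,8R,10S)-8,11-(isopropylidenedioxy)guai-4-en-3-one F1, the 1-epimer of 20 with H1 and H10 cis. Epimerization of C1 through the dienolate (NaOMe, MeOH, rt) should then return to the route at 20.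

2. Step 9. What may go wrong: slow oxidative cyclization to the seven-membered ring, so that allene oligomerization or intermolecular coupling overtakes ring closure. Fallback: set out from 12 and exchange the allene for a vinyl carbinol whose hydroxyl is eliminated after the ring closure.
   - Oxidative cleavage of the methallyl alkene (OsO4 cat., NaIO4, 2,6-lutidine, dioxane/H2O) should give 1-[(4R,5S)-5-(but-2-yn-1-yl)-2,2,6,6-tetramethyl-1,3-dioxan-4-yl]propan-2-one F2.
   - Vinylmagnesium bromide (THF, −78 °C) should give 1-[(4R,5S)-5-(but-2-yn-1-yl)-2,2,6,6-tetramethyl-1,3-dioxan-4-yl]-2-methylbut-3-en-2-ol F3 as both carbinol epimers; its fully substituted carbinol carbon favours chain folding.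
   - Enyne Pauson–Khand cyclocarbonylation ([Rh(CO)2Cl]2, CO, toluene, 90 °C) should give (7S,8R)-10-hydroxy-8,11-(isopropylidenedioxy)guai-4-en-3-one F4, with the cyclopentenone again closed last.
   - Dehydration (Burgess reagent, toluene, 60 °C, then DBU to bring any double-bond isomers into conjugation) should return to the route at 17.

3. Step 13. What may go wrong: ionization or elimination of the tertiary C11 alcohol under Lewis-acid acylation, or isomerization of the angelate to the tiglate. Fallback: set out from 21 and reverse the order of the two acylations with a temporary silyl group.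
   - Selective silylation of the secondary hydroxyl (TESCl, imidazole, CH2Cl2, 0 °C) should give (1R,7S,8R,10S)-11-hydroxy-8-(triethylsilyloxy)guai-4-en-3-one F5.
   - Forcing acetylation of the tertiary hydroxyl while no angelate is present (Ac2O, DMAP, Et3N, 50 °C) should give (1R,7S,8R,10S)-11-acetoxy-8-(triethylsilyloxy)guai-4-en-3-one F6.
   - Desilylation under weakly acidic conditions that avoid acetyl migration (HF·pyridine, THF, 0 °C) should give (1R,7S,8R,10S)-11-acetoxy-8-hydroxyguai-4-en-3-one F7.
   - Angeloylation with mixed anhydride 23 (toluene, 80 °C) then comes back to the route at 25.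

**Further compounds**

F1 | step 10 | (1S,7S,8R,10S)-8,11-(isopropylidenedioxy)guai-4-en-3-one | CC1(C)O[C@@H]2C[C@H](C)[C@@H]3CC(=O)C(C)=C3C[C@@H]2C(C)(C)O1
F2 | step 9 | 1-[(4R,5S)-5-(but-2-yn-1-yl)-2,2,6,6-tetramethyl-1,3-dioxan-4-yl]propan-2-one | CC1(C)O[C@H](CC(C)=O)[C@H](CC#CC)C(C)(C)O1
F3 | step 9 | 1-[(4R,5S)-5-(but-2-yn-1-yl)-2,2,6,6-tetramethyl-1,3-dioxan-4-yl]-2-methylbut-3-en-2-ol (both carbinol epimers) | CC1(C)O[C@H](CC(C)(O)C=C)[C@H](CC#CC)C(C)(C)O1
F4 | step 9 | (7S,8R)-10-hydroxy-8,11-(isopropylidenedioxy)guai-4-en-3-one (mixture at C1 and C10) | CC1(C)O[C@@H]2CC(C)(O)C3CC(=O)C(C)=C3C[C@@H]2C(C)(C)O1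
F5 | step 13 | (1R,7S,8R,10S)-11-hydroxy-8-(triethylsilyloxy)guai-4-en-3-one | CC[Si](CC)(CC)O[C@@H]1C[C@H](C)[C@H]2CC(=O)C(C)=C2C[C@@H]1C(C)(C)O
F6 | step 13 | (1R,7S,8R,10S)-11-acetoxy-8-(triethylsilyloxy)guai-4-en-3-one | CC[Si](CC)(CC)O[C@@H]1C[C@H](C)[C@H]2CC(=O)C(C)=C2C[C@@H]1C(C)(C)OC(C)=O
F7 | step 13 | (1R,7S,8R,10S)-11-acetoxy-8-hydroxyguai-4-en-3-one | O[C@@H]1C[C@H](C)[C@H]2CC(=O)C(C)=C2C[C@@H]1C(C)(C)OC(C)=O
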